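# Proposed synthesis of the target

Flavanone numbering is used throughout (O1, C2, C3, C4, C4a, C5–C8, C8a; ring B carbons primed). Compound numbers are those of the steps below.

## The problem

The target (13) is a flavanone: benzene ring A is fused to dihydropyranone ring C, whose C2 carries the 4-hydroxyphenyl ring B. Ring A is fully differentiated, with a free, carbonyl-chelated hydroxyl at C5, the prenyl group at C6, a methyl ether at C7, hydrogen at C8 and the ring oxygen O1 on C8a. A synthesis must therefore decide which of three phloroglucinol-type oxygens is methylated, which one closes ring C, and where the prenyl group sits relative to them. The only stereocentre, C2 (S), has no neighbouring stereocentre to control it and must be set by a chiral catalyst or reagent. It is also fragile: C2 is a benzylic ether carbon β to the ketone and para to a phenol, so base, strong acid or heat can open ring C by retro-oxa-Michael reaction and reclose it as the racemate. The prenyl alkene rules out hydrogenation and strong protic or Lewis acids, under which it cyclises onto the adjacent C5 hydroxyl. The enabling feature is ring C itself. Its bonds O1–C2 and C3–C4 flank a C2–C3 unit that, with ring B attached, is 4-vinylphenol (9). The chain O1–C8a–C4a–C4 is the oxygen-to-carbonyl-carbon chain of a salicylaldehyde (7), which is a hydroxy-substituted ortho-quinone methide in its protonated or tautomeric form.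

## Retrosynthesis

**13 from 12.** The last bond cut is the O–CH3 bond at C5. Keeping this oxygen methylated as far as flavanone 12 lets ring A derive from a phenol with a mirror plane and leaves only one free hydroxyl to become O1 in the ring-forming step. Of the methyl ethers in 12, only the C5 one sits peri to the C4 carbonyl, so a chelating magnesium halide should remove that methyl group alone. A more labile group at C5 would have required desymmetrising ring A earlier. The forward step must spare the prenyl alkene and the C2–O1 bond.

**12 from 11.** The C4 ketone is taken back to the secondary alcohol of flavan-4-ol 11. No skeletal bond is cut. The point is that C4 then has the oxidation level an aldehyde carbon reaches after one C–C bond formation. The cost is one oxidation, which must select a benzylic alcohol beside a free phenol and an alkene. The gain is that the C4 configuration need not be controlled, since it disappears.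

**11 from 7 and 9.** Ring C is opened at C3–C4 and O1–C2, giving salicylaldehyde 7 and 4-vinylphenol 9.
- Cutting O1–C2 alone (oxa-Michael closure) would rely on the same equilibrium that racemises flavanones.
- Cutting C2–C1' (conjugate arylation) requires the heterocycle to exist first.
- Cutting O1–C8a requires a leaving group on an electron-rich arene.

The two-bond cut divides the molecule into two achiral aromatic pieces of similar size. It removes ring C and both stereocentres in one operation. The forward reaction is a polar [4+2] annulation under a chiral Brønsted acid, which must control the face at which C2 is formed and tolerate the free phenol and the prenyl group. Because 11 is a trioxygenated benzylic alcohol that acid can ionise, three precautions are built in: the acid is levelled by the basic carbonyl of 7, 9 is added slowly at low temperature, and 11 is oxidised without storage.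

**9 from 8.** 4-Vinylphenol polymerises on storage, so it is released from its acetate 8 immediately before use.

**7 from 6.** The formyl carbon (C4) is removed by cutting C4–C4a. Phenol 6 has a mirror plane through C1 and C4, so its two ortho positions are identical and an ortho-selective formylation can give only 7. Formylating a ring already differentiated at its oxygens would mean choosing between two similar positions.

**6 from 5, and 5 from 2 and 3 via 4, and 2 from 1.** The prenyl group is detached at the aryl–CH2 bond. The carbon between the two methoxy groups of silyl ether 2 is the site of cooperative directed lithiation. Aryllithium 4 is then alkylated by prenyl bromide 3 to give 5, and desilylation frees 6. Electrophilic prenylation of 1 would favour the position next to the hydroxyl and expose the alkene to acid. The triisopropylsilyl group is chosen because it neither directs lithiation nor migrates to carbon. Commercial 1 already contains the whole oxygenation pattern.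

## Roads not taken

Alternative 1: Ring A is disconnected at C5–C6, C7–C8 and C4a–C5. This leaves ring C as an enantioenriched dihydropyranone carrying a diazoacetyl group at the future C8a, namely (2S)-2-[4-(tert-butyldimethylsilyloxy)phenyl]-6-(diazoacetyl)-2,3-dihydro-4H-pyran-4-one A2, together with the ynol ether 1-methoxy-5-methylhex-4-en-1-yne A3.
- **Forward key step:** irradiation of A2 causes Wolff rearrangement to a vinylketene. Ketene–alkyne [2+2] addition with A3 forms C5–C6 and C7–C8. Heating opens the cyclobutenone (4π) and closes C4a–C5 (6π) to give, after tautomerisation, the target's 4'-O-tert-butyldimethylsilyl ether A1. From A1 only a fluoride desilylation would remain to reach 13.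
- **Merits:** the polarity of the ynol ether A3 fixes prenyl at C6 and methoxy at C7. The C5 hydroxyl of A1 is formed free and the ketone is already present, so neither the oxidation nor the demethylation of the chosen route is needed. C2 would be set by an asymmetric hetero-Diels–Alder reaction, a well-established reaction class. In these respects this road is better.
- **Weak points:** A2 and A3 each need several steps, and A3 is a sensitive 1-alkoxyalkyne. The enone chromophore of A2 competes for light. The thermal stage heats A1 as it forms, and A1 is a 5-hydroxyflavanone, the very structure that racemises by ring opening. The ketene can also be trapped by the prenyl alkene.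
- **Comparison:** the chosen plan offers convergence, brevity and a ring closure at low temperature. In return it accepts an unprecedented enantioselective step and a late demethylation, neither of which the road through A1 needs.

Alternative 2: The cut is O1–C8a. The precursor is the silylated aldol (3S)-1-[6-fluoro-2,4-dimethoxy-3-(3-methylbut-2-enyl)phenyl]-3-[4-(methoxymethoxy)phenyl]-3-(triethylsilyloxy)propan-1-one A5.
- **Forward key step:** catalytic CsF releases the C2 alkoxide of A5, which displaces fluoride at C8a. The fluoride set free continues the desilylation. The product is (2S)-5,7-dimethoxy-2-[4-(methoxymethoxy)phenyl]-6-(3-methylbut-2-enyl)chroman-4-one A4. From A4 the target would still require removal of the methoxymethyl group and of the C5 methyl group.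
- **Merits:** the C2–O bond is neither made nor broken on the way from A5 to A4, so the stereocentre comes from a dependable asymmetric aldol or reduction and is retained. The ketone is in place, and ring C never passes through an acid-labile flavan-4-ol. This is safer for C2 than the chosen key step.
- **Weak points:** the arene of A5 is electron-rich, and the single activating acyl group is weakened as an acceptor by the ortho and para methoxy groups at C5 and C7. Substitution must therefore compete with retro-aldol cleavage and β-elimination of the β-alkoxide. A5 requires fluorine, two methoxy groups, the prenyl group and the acyl chain to be placed around one ring in fixed order. The endgame from A4 needs two deprotections, one of them acidic next to the prenyl group.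
- **Comparison:** the chosen plan is shorter and needs no fluoroarene, but it shares the C5 demethylation with the road through A4 and carries the higher risk at C2.

Alternative 3: The cut is C3=C4 of a 2H-chromene. The precursor is the diene tert-butyl{4-[(1S)-1-{2-[1-(tert-butyldimethylsilyloxy)vinyl]-3,5-dimethoxy-4-(3-methylbut-2-enyl)phenoxy}prop-2-enyl]phenoxy}dimethylsilane A7.
- **Forward key step:** ring-closing metathesis of A7 with second-generation Grubbs catalyst, RuCl2(=CHPh)(PCy3)(H2IMes), gives (2S)-4-(tert-butyldimethylsilyloxy)-2-[4-(tert-butyldimethylsilyloxy)phenyl]-5,7-dimethoxy-6-(3-methylbut-2-enyl)-2H-chromene A6. This compound A6 is the silyl enol ether of the flavanone.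
- **Merits:** C2 would be set from 6 after ortho-acetylation by an asymmetric allylic etherification ([Ir(cod)Cl]2 with a chiral phosphoramidite) of predictable sense. A6 collapses to the ketone under mild fluoride treatment, so no oxidation is needed.
- **Weak points:** the allylic aryl ether of A7 is both allylic and para-oxybenzylic and its leaving group is an acylphenol-type oxygen, so ionisation or sigmatropic shift threatens C2 during the heated metathesis. The 1,1-disubstituted silyl enol ether is flanked by two ortho substituents and is a slow metathesis partner. The prenyl alkene is a competing olefin that can lose isobutene. The etherification must use a chelated, hindered phenol. The sequence is also longer.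
- **Comparison:** the road through A7 and A6 has the better-understood stereochemistry. The chosen plan has fewer steps and no olefin chemistry in the presence of the prenyl group.

Key step: step 6

Assumption: the acid in step 6 is whichever enantiomer gives the 2S,4S product. The sense of induction cannot be predicted for this new reaction; the two enantiomers of the acid are equally accessible.

## Route

Step 1
Reactants: 1 3,5-dimethoxyphenol
Product: 2 (3,5-dimethoxyphenoxy)triisopropylsilane
Conditions: TIPSCl, imidazole, DMF, rt
Reagents that add atoms: triisopropylsilyl chloride (TIPSCl), CC(C)[Si](Cl)(C(C)C)C(C)C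
Why: Standard silylation of a phenol with a silyl chloride and imidazole; the bulky triisopropylsilyl group is chosen because it neither directs lithiation nor migrates from oxygen to carbon in step 2.

Step 2
Reactants: 2 (3,5-dimethoxyphenoxy)triisopropylsilane, 3 prenyl bromide (1-bromo-3-methylbut-2-ene)
Product: 5 [3,5-dimethoxy-4-(3-methylbut-2-enyl)phenoxy]triisopropylsilane, via aryllithium 4 (not isolated)
Conditions: n-BuLi, THF, 0 °C to rt; then 3, −78 °C to rt
Reagents that add atoms: none
Why: Directed ortho-metalation: the C–H between the two methoxy groups is acidified and coordinated by both, while the positions beside the bulky, poorly coordinating silyloxy group are shielded, so 4 should form regioselectively; SN2 alkylation of the aryllithium by the primary allylic bromide then installs the prenyl group, as is routine for 2,6-dimethoxyphenyllithiums.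

Step 3
Reactants: 5 [3,5-dimethoxy-4-(3-methylbut-2-enyl)phenoxy]triisopropylsilane
Product: 6 3,5-dimethoxy-4-(3-methylbut-2-enyl)phenol
Conditions: TBAF, AcOH, THF, 0 °C to rt
Reagents that add atoms: none
Why: Fluoride-induced cleavage of an aryl silyl ether; buffering with acetic acid prevents build-up of phenoxide, and the conditions do not affect the prenyl alkene.

Step 4
Reactants: 6 3,5-dimethoxy-4-(3-methylbut-2-enyl)phenol
Product: 7 6-hydroxy-2,4-dimethoxy-3-(3-methylbut-2-enyl)benzaldehyde
Conditions: MgCl2, Et3N, (CH2O)n, MeCN, reflux; then cold 1 M HCl
Reagents that add atoms: paraformaldehyde (as formaldehyde), C=O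
Why: Casnati–Skattebøl ortho-formylation, a magnesium-mediated ortho-hydroxymethylation of the phenol followed in the same flask by hydride transfer to a second formaldehyde; because 6 has a mirror plane both ortho positions are identical and only 7 can form, and the weakly basic medium spares the prenyl group.

Step 5
Reactants: 8 4-acetoxystyrene
Product: 9 4-vinylphenol
Conditions: K2CO3 (0.2 equiv), MeOH, 0 °C to rt; AcOH; used at once
Reagents that add atoms: none
Why: Base-catalysed methanolysis of an aryl acetate; mild conditions and immediate use avoid polymerisation of the vinylphenol.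

Step 6
Reactants: 7 6-hydroxy-2,4-dimethoxy-3-(3-methylbut-2-enyl)benzaldehyde, 9 4-vinylphenol
Product: 11 (2S,4S)-2-(4-hydroxyphenyl)-5,7-dimethoxy-6-(3-methylbut-2-enyl)chroman-4-ol, via para-quinone methide 10 (not isolated)
Conditions: 3,3'-bis(2,4,6-triisopropylphenyl)-1,1'-binaphthyl-2,2'-diyl N-(trifluoromethylsulfonyl)phosphoramide (5 mol%, enantiomer giving 2S,4S), 7 (1.2 equiv), PhMe/CH2Cl2, −30 °C, 9 added over 8 h; Et3N quench
Reagents that add atoms: none
Why: Proposed new method: the acid, much stronger than a phosphoric acid, should protonate the unusually basic (vinylogous carbonate) carbonyl of 7 to a hydroxy-substituted ortho-quinone methide cation held as a contact ion pair, while an oxygen of the same anion hydrogen-bonds the OH of 9 and raises the nucleophilicity of its terminal carbon. That carbon adds to C4 (C3–C4 bond) to give para-quinone methide 10, whose methide carbon is then attacked by the ring A hydroxyl (O1–C2 bond) in a 6-exo-trig oxa-conjugate addition that closes ring C, so the process is a stepwise polar [4+2]. The closest known reaction types are acid-mediated [4+2] annulations of salicylaldehyde-derived oxocarbenium or ortho-quinone methide ions with styrenes (racemic, normally run with an orthoformate to give 4-alkoxyflavans), chiral phosphoric acid catalysed cycloadditions of 4-aryl ortho-quinone methides with vinylphenols, and confined-acid intramolecular [4+2] reactions of salicylaldehyde-derived ortho-quinone methides; an enantioselective intermolecular reaction of a free salicylaldehyde has not been shown. C4 is set in the C–C bond formation by the face of the ion-paired cation that the 3,3'-aryl groups of the catalyst leave open. C2 is set in the ring closure, where a chair-like transition state with ring B pseudo-equatorial and cis to the C4 hydroxyl relays the C4 configuration while the catalyst remains bound to the quinone methide oxygen, so the 2,4-cis (2S,4S) isomer is expected. Regioselectivity of closure is secured by the C5 methyl ether, which leaves the C8a hydroxyl as the only nucleophile; chemoselectivity over oligomerisation of 9 and over ionisation of the product at C4 is sought through levelling of the acid by the basic carbonyl of 7, slow addition of 9 to excess 7, low temperature and an amine quench. The prenyl alkene is far less nucleophilic than the hydrogen-bonded vinylphenol and should not compete, and only C2 has to survive because C4 is oxidised in step 7.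

Step 7
Reactants: 11 (2S,4S)-2-(4-hydroxyphenyl)-5,7-dimethoxy-6-(3-methylbut-2-enyl)chroman-4-ol
Product: 12 (2S)-2-(4-hydroxyphenyl)-5,7-dimethoxy-6-(3-methylbut-2-enyl)chroman-4-one
Conditions: activated MnO2, CH2Cl2, rt (11 used without storage)
Reagents that add atoms: none
Why: Heterogeneous MnO2 oxidation of an activated benzylic alcohol (the carbinol is attached to a trioxygenated arene); the neutral conditions should leave the phenol, the prenyl alkene and the C2 ether untouched, and since C4 becomes sp2 the cis/trans composition of 11 is irrelevant while C2 is not involved.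

Step 8
Reactants: 12 (2S)-2-(4-hydroxyphenyl)-5,7-dimethoxy-6-(3-methylbut-2-enyl)chroman-4-one
Product: 13 (2S)-5-hydroxy-2-(4-hydroxyphenyl)-7-methoxy-6-(3-methylbut-2-enyl)chroman-4-one
Conditions: MgI2·OEt2 (3 equiv), THF, 50 °C; then cold 0.5 M HCl
Reagents that add atoms: none
Why: Chelation-controlled ether cleavage: magnesium bridges the C4 carbonyl and the C5 methoxy oxygen and iodide removes the methyl group by SN2 substitution, whereas the C7 methyl ether cannot chelate and stays; the aprotic, weakly Lewis acidic medium is chosen to spare the prenyl alkene and the C2–O1 bond, so the 2S centre is carried through.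

## Compound list

1 | 3,5-dimethoxyphenol | COc1cc(O)cc(OC)c1 | starting material
2 | (3,5-dimethoxyphenoxy)triisopropylsilane | COc1cc(O[Si](C(C)C)(C(C)C)C(C)C)cc(OC)c1 | intermediate
3 | prenyl bromide (1-bromo-3-methylbut-2-ene) | CC(C)=CCBr | starting material
4 | [2,6-dimethoxy-4-(triisopropylsilyloxy)phenyl]lithium | [Li]c1c(OC)cc(O[Si](C(C)C)(C(C)C)C(C)C)cc1OC | intermediate (not isolated)
5 | [3,5-dimethoxy-4-(3-methylbut-2-enyl)phenoxy]triisopropylsilane | COc1cc(O[Si](C(C)C)(C(C)C)C(C)C)cc(OC)c1CC=C(C)C | intermediate
6 | 3,5-dimethoxy-4-(3-methylbut-2-enyl)phenol | COc1cc(O)cc(OC)c1CC=C(C)C | intermediate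
7 | 6-hydroxy-2,4-dimethoxy-3-(3-methylbut-2-enyl)benzaldehyde | COc1cc(O)c(C=O)c(OC)c1CC=C(C)C | intermediate
8 | 4-acetoxystyrene | CC(=O)Oc1ccc(C=C)cc1 | starting material
9 | 4-vinylphenol | C=Cc1ccc(O)cc1 | intermediate
10 | 4-{(3S)-3-hydroxy-3-[6-hydroxy-2,4-dimethoxy-3-(3-methylbut-2-enyl)phenyl]propylidene}cyclohexa-2,5-dien-1-one | COc1cc(O)c([C@@H](O)CC=C2C=CC(=O)C=C2)c(OC)c1CC=C(C)C | intermediate (not isolated)
11 | (2S,4S)-2-(4-hydroxyphenyl)-5,7-dimethoxy-6-(3-methylbut-2-enyl)chroman-4-ol | COc1cc2c(c(OC)c1CC=C(C)C)[C@@H](O)C[C@@H](c1ccc(O)cc1)O2 | intermediate
12 | (2S)-2-(4-hydroxyphenyl)-5,7-dimethoxy-6-(3-methylbut-2-enyl)chroman-4-one | COc1cc2c(c(OC)c1CC=C(C)C)C(=O)C[C@@H](c1ccc(O)cc1)O2 | intermediate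
13 | (2S)-5-hydroxy-2-(4-hydroxyphenyl)-7-methoxy-6-(3-methylbut-2-enyl)chroman-4-one | COc1cc2c(c(O)c1CC=C(C)C)C(=O)C[C@@H](c1ccc(O)cc1)O2 | target

## Step count and risk assessment

Total step count: 8. Longest linear sequence: 7 steps (steps 1, 2, 3, 4, 6, 7, 8); step 5 is a one-step side branch.

**Step 6 (key step, proposed new method).** The most likely failure is erosion of the C2 configuration through reversible acid-induced opening of the product at O1–C2 combined with ionisation at C4. Cationic oligomerisation of 9, elimination at C4 and a second arylation at C4 are further threats. The electron-rich aldehyde may also be too weak an electrophile, in which case oligomerisation of 9 would dominate. The fallback uses known chemistry, sets out from 7 and returns at 12: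
- Addition of MeMgBr (THF, 0 °C) to 7 gives 2-(1-hydroxyethyl)-3,5-dimethoxy-4-(3-methylbut-2-enyl)phenol F1.
- MnO2 (CH2Cl2, rt) oxidises it to 1-[6-hydroxy-2,4-dimethoxy-3-(3-methylbut-2-enyl)phenyl]ethanone F2.
- Condensation with N,N-dimethylformamide dimethyl acetal (toluene, 90 °C) gives (E)-3-(dimethylamino)-1-[6-hydroxy-2,4-dimethoxy-3-(3-methylbut-2-enyl)phenyl]prop-2-en-1-one F3.
- Brief treatment with dilute HCl in CH2Cl2 closes it, with loss of dimethylamine, to 5,7-dimethoxy-6-(3-methylbut-2-enyl)-4H-chromen-4-one F4.
- Enantioselective conjugate addition of 4-hydroxyphenylboronic acid to F4 should give 12 directly. Conditions: Pd(OCOCF3)2, 4-tert-butyl-2-(pyridin-2-yl)-4,5-dihydrooxazole (the ligand antipode that delivers 2S), NH4PF6, water, 1,2-dichloroethane, 60 °C.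

**Step 8.** The most likely failure is opening of ring C by retro-oxa-Michael reaction at the magnesium-chelated stage, which would racemise C2 and is assisted by electron push from the free 4'-hydroxyl. A slow reaction, caused by the phenol sequestering the reagent, would prolong exposure and allow cyclisation of the prenyl group onto the freed C5 hydroxyl. The fallback sets out from 12 and returns at 13:
- Silylation (TIPSCl, imidazole, DMF) gives (2S)-5,7-dimethoxy-6-(3-methylbut-2-enyl)-2-[4-(triisopropylsilyloxy)phenyl]chroman-4-one F5.
- The same chelation-controlled cleavage with less MgI2·OEt2 at lower temperature gives (2S)-5-hydroxy-7-methoxy-6-(3-methylbut-2-enyl)-2-[4-(triisopropylsilyloxy)phenyl]chroman-4-one F6.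
- TBAF buffered with AcOH (THF, 0 °C) releases 13.

**Step 7.** The most likely failure is oxidation at the free para-alkylphenol (phenoxyl radical or quinone methide formation with opening of ring C) competing with oxidation of the hindered C4 carbinol. Ionisation at C4 on acidic sites of the oxide is also possible. The fallback sets out from 11 and returns at 12:
- Phenol-selective silylation (TBSCl, imidazole, DMF, 0 °C) gives (2S,4S)-2-[4-(tert-butyldimethylsilyloxy)phenyl]-5,7-dimethoxy-6-(3-methylbut-2-enyl)chroman-4-ol F7.
- Dess–Martin periodinane with NaHCO3 (CH2Cl2) gives (2S)-2-[4-(tert-butyldimethylsilyloxy)phenyl]-5,7-dimethoxy-6-(3-methylbut-2-enyl)chroman-4-one F8.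
- TBAF/AcOH gives 12.

**Step 2.** The most likely failures are allylic transposition in the alkylation (attack at the tertiary terminus of the prenyl unit), halogen–lithium exchange with homocoupling, or partial metalation beside the silyloxy group. The fallback sets out from 2 and returns at 5:
- Aryllithium 4 is quenched with allyl bromide, for which transposition has no consequence, to give (4-allyl-3,5-dimethoxyphenoxy)triisopropylsilane F9.
- Cross-metathesis with 2-methylbut-2-ene using second-generation Grubbs catalyst, RuCl2(=CHPh)(PCy3)(H2IMes), in CH2Cl2 at 40 °C converts the allyl group into the prenyl group of 5, with loss of propene.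

## Further compounds

F1 | step 6 | 2-(1-hydroxyethyl)-3,5-dimethoxy-4-(3-methylbut-2-enyl)phenol (racemic) | COc1cc(O)c(C(C)O)c(OC)c1CC=C(C)C
F2 | step 6 | 1-[6-hydroxy-2,4-dimethoxy-3-(3-methylbut-2-enyl)phenyl]ethanone | COc1cc(O)c(C(C)=O)c(OC)c1CC=C(C)C
F3 | step 6 | (E)-3-(dimethylamino)-1-[6-hydroxy-2,4-dimethoxy-3-(3-methylbut-2-enyl)phenyl]prop-2-en-1-one | COc1cc(O)c(C(=O)/C=C/N(C)C)c(OC)c1CC=C(C)C
F4 | step 6 | 5,7-dimethoxy-6-(3-methylbut-2-enyl)-4H-chromen-4-one | COc1cc2occc(=O)c2c(OC)c1CC=C(C)C
F5 | step 8 | (2S)-5,7-dimethoxy-6-(3-methylbut-2-enyl)-2-[4-(triisopropylsilyloxy)phenyl]chroman-4-one | COc1cc2c(c(OC)c1CC=C(C)C)C(=O)C[C@@H](c1ccc(O[Si](C(C)C)(C(C)C)C(C)C)cc1)O2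
F6 | step 8 | (2S)-5-hydroxy-7-methoxy-6-(3-methylbut-2-enyl)-2-[4-(triisopropylsilyloxy)phenyl]chroman-4-one | COc1cc2c(c(O)c1CC=C(C)C)C(=O)C[C@@H](c1ccc(O[Si](C(C)C)(C(C)C)C(C)C)cc1)O2
F7 | step 7 | (2S,4S)-2-[4-(tert-butyldimethylsilyloxy)phenyl]-5,7-dimethoxy-6-(3-methylbut-2-enyl)chroman-4-ol | COc1cc2c(c(OC)c1CC=C(C)C)[C@@H](O)C[C@@H](c1ccc(O[Si](C)(C)C(C)(C)C)cc1)O2
F8 | step 7 | (2S)-2-[4-(tert-butyldimethylsilyloxy)phenyl]-5,7-dimethoxy-6-(3-methylbut-2-enyl)chroman-4-one | COc1cc2c(c(OC)c1CC=C(C)C)C(=O)C[C@@H](c1ccc(O[Si](C)(C)C(C)(C)C)cc1)O2
F9 | step 2 | (4-allyl-3,5-dimethoxyphenoxy)triisopropylsilane | C=CCc1c(OC)cc(O[Si](C(C)C)(C(C)C)C(C)C)cc1OC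
A1 | alternative 1 | (2S)-2-[4-(tert-butyldimethylsilyloxy)phenyl]-5-hydroxy-7-methoxy-6-(3-methylbut-2-enyl)chroman-4-one | COc1cc2c(c(O)c1CC=C(C)C)C(=O)C[C@@H](c1ccc(O[Si](C)(C)C(C)(C)C)cc1)O2
A2 | alternative 1 | (2S)-2-[4-(tert-butyldimethylsilyloxy)phenyl]-6-(diazoacetyl)-2,3-dihydro-4H-pyran-4-one | [N-]=[N+]=CC(=O)C1=CC(=O)C[C@@H](c2ccc(O[Si](C)(C)C(C)(C)C)cc2)O1
A3 | alternative 1 | 1-methoxy-5-methylhex-4-en-1-yne | COC#CCC=C(C)C
A4 | alternative 2 | (2S)-5,7-dimethoxy-2-[4-(methoxymethoxy)phenyl]-6-(3-methylbut-2-enyl)chroman-4-one | COc1cc2c(c(OC)c1CC=C(C)C)C(=O)C[C@@H](c1ccc(OCOC)cc1)O2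
A5 | alternative 2 | (3S)-1-[6-fluoro-2,4-dimethoxy-3-(3-methylbut-2-enyl)phenyl]-3-[4-(methoxymethoxy)phenyl]-3-(triethylsilyloxy)propan-1-one | COc1cc(F)c(C(=O)C[C@H](O[Si](CC)(CC)CC)c2ccc(OCOC)cc2)c(OC)c1CC=C(C)C
A6 | alternative 3 | (2S)-4-(tert-butyldimethylsilyloxy)-2-[4-(tert-butyldimethylsilyloxy)phenyl]-5,7-dimethoxy-6-(3-methylbut-2-enyl)-2H-chromene | COc1cc2c(c(OC)c1CC=C(C)C)C(O[Si](C)(C)C(C)(C)C)=C[C@@H](c1ccc(O[Si](C)(C)C(C)(C)C)cc1)O2
A7 | alternative 3 | tert-butyl{4-[(1S)-1-{2-[1-(tert-butyldimethylsilyloxy)vinyl]-3,5-dimethoxy-4-(3-methylbut-2-enyl)phenoxy}prop-2-enyl]phenoxy}dimethylsilane | COc1cc(O[C@@H](C=C)c2ccc(O[Si](C)(C)C(C)(C)C)cc2)c(C(=C)O[Si](C)(C)C(C)(C)C)c(OC)c1CC=C(C)C
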